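Each product molecule takes one partner while the catalyst comes back unchanged, so the product counted in a flask is also the partner spent on it.

- east: left-handed substrate 5 mM; right-handed substrate 5 mM; partner 15 mM; catalyst 25 µM; the very flask that is asked about, followed so far
- flask: left-handed substrate 5.0 mM; partner 15.0 mM; catalyst 25 µM; right-handed substrate 5.0 mM; time 2.0 min

east run (percent of the left-handed substrate and right-handed substrate together charged)

| time / s | left-handed product / % | right-handed product / % | left-handed substrate / % |
|---|---|---|---|
| 10.0 | 6.7 | 3.3 | 43.3 |
| 20.0 | 10.1 | 4.3 | 42.2 |
| 50.0 | 11.7 | 4.9 | 40.7 |

(readings scatter by 0.5 percentage points)

- catalyst is single-handed; left-handed substrate and right-handed substrate are mirror images of each other, charged as a racemate, each of them at the stated concentration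
- what may be going on: partner + catalyst + left-handed substrate -> catalyst + left-handed product; partner + catalyst + right-handed substrate -> catalyst + right-handed product; left-handed substrate <-> right-handed substrate; partner <-> dormant form; partner -> decomposition product; partner -> decomposed reagent
- an excess is the difference of the two amounts in percent of their sum
- an excess is below zero if the other one leads

- excess of left-handed product over right-handed product in the product at 12 s
- excess of left-handed product over right-handed product in the product at 2.0 min
- part of the left-handed substrate and right-handed substrate charged together that has reacted at 2.0 min

The east run is this same flask followed so far, and I had to decide whether waiting or more partner was the way to more conversion in the next run. The two products together read 10.0% at 10.0 s, 14.4% at 20.0 s and 16.6% at 50.0 s, a gain that slowed, while the left-handed substrate read 43.3% at the first of these times and 40.7% at the last, so I looked to c partner. By 50.0 s the product had spent 1.66 mM of the 15 mM charged, so a side path had to be taking the partner. The reading gives 11.1% as the yield on partner, the part of the charged partner that ends in product. In the listed steps, product formation and the one-way losses of partner are each proportional to c partner, and the return from the dormant form is proportional to c dormant form, which is filled from the partner, so I took the yield on partner to drift with the substrate rather than with the partner charge. I therefore expected conversion to follow the partner charge, and I committed to about 16.6% for this flask, with a small tail. My decision was to leave this charge alone and raise the partner next time.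

The forecast gave 38.5%, 40.5% and 17.5%, holding that “the partner must be dying by a side path”.

The flask gave 36.2%, 36.4% and 19.6%, within the forecast's margins.

    partner + catalyst + left-handed substrate → catalyst + left-handed product (k = 73000 L² mol⁻² s⁻¹)
    partner + catalyst + right-handed substrate → catalyst + right-handed product (k = 33000 L² mol⁻² s⁻¹)
    left-handed substrate ⇌ right-handed substrate (k = 0.0410 s⁻¹)
    partner ⇌ dormant form (K = 1.40, k = 0.0420 s⁻¹)
    partner → decomposition product (k = 1.30 × 10⁻⁴ s⁻¹)
    partner → decomposed reagent (k = 0.0740 s⁻¹)

At 2.00 min the partner, the limiting reagent, stood at 1.1% of its charge, less than the left-handed substrate's 80%, and the yield on partner was 13.1%. For the neighbouring flask with 60 mM of partner, 11.1% foretold 66.4% reacted. That flask reached 58.9%, a yield on partner of 9.82%, lower than in this flask, with its left-handed substrate down to 41% of its charge.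

The readings are calculated from invented constants; the scatter is artificial.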